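**Retrosynthetic overview**

- The strategy rests on ring A, a pentasubstituted resorcinol: C1 OMe, C2 prenyl, C3 OH, C4 H, C5 (E)-styryl, C6 prenyl, with meta oxygens at C1 and C3 that must be told apart.
- The final C3–O–Si and C1–O–CH3 disconnections lead back to a phenol with C1–OH free and C3–O silylated.
- Ring A is cut across C1–C2, C3–C4 and C1–C6 into a 4-prenyl-3-styrylcyclobutenone (supplying C1, C4, C5, C6) and a prenyl-bearing triisopropylsiloxyalkyne (supplying C2, C3): a Danheiser benzannulation.
- The cyclobutenone comes from a prenylketene/ethoxyacetylene [2+2] cycloaddition, then styryllithium addition with 1,3-carbonyl transposition; the siloxyalkyne comes from an ester by Kowalski ynolate formation and O-silylation.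
- Ring order: the four-membered ring first, then ring A; the phenyl ring is bought.

Key step: step 8

Remark: prenyl means 3-methylbut-2-en-1-yl and styryl means (E)-2-phenylethenyl; the cyclobutenones are used racemic, because their one stereocentre becomes aromatic C6.

**Step 1**
Reactants: 1 2-methylbut-3-en-2-ol; 2 triethyl orthoacetate
Product: 4 ethyl 5-methylhex-4-enoate, via mixed ketene acetal 3 (not isolated)
Conditions: 2 (excess), cat. EtCO2H, 140 °C, EtOH distilled off
Reagents that add atoms: none
Why: Johnson–Claisen rearrangement: acid-catalysed exchange gives ketene acetal 3, whose [3,3]-sigmatropic shift trades the tertiary allylic C–O bond for a new C–C bond and creates the trisubstituted alkene of the prenyl unit; no stereocentre is formed.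

**Step 2**
Reactants: 4 ethyl 5-methylhex-4-enoate
Product: 5 5-methylhex-4-enoic acid
Conditions: LiOH, THF/H2O, rt; then cold 1 M HCl to pH 3
Reagents that add atoms: lithium hydroxide [Li+].[OH-]
Why: Ester saponification by acyl substitution with hydroxide; the isolated trisubstituted alkene should tolerate the base and a brief cold acidification.

**Step 3**
Reactants: 5 5-methylhex-4-enoic acid
Product: 6 5-methylhex-4-enoyl chloride
Conditions: (COCl)2, cat. DMF, CH2Cl2, 0 °C to rt; volatiles removed, used crude
Reagents that add atoms: oxalyl chloride ClC(=O)C(=O)Cl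
Why: Acid chloride formation through the chloroiminium species from DMF and oxalyl chloride; the by-products are gases and the low temperature should keep HCl from adding to the alkene.

**Step 4**
Reactants: 6 5-methylhex-4-enoyl chloride; 7 ethoxyacetylene
Product: 9 3-ethoxy-4-(3-methylbut-2-en-1-yl)cyclobut-2-en-1-one (racemic), via prenylketene 8 (not isolated)
Conditions: 7 (3 equiv), Et3N (slow addition), Et2O, 0 °C to rt
Reagents that add atoms: none
Why: Dehydrochlorination gives aldoketene 8, which is trapped in situ by the ynol ether in a regioselective ketene–alkyne [2+2] cycloaddition (the nucleophilic terminal CH of 7 bonds to the ketene carbonyl carbon), so ethoxy ends at C3 and prenyl at C4; the C4 stereocentre forms racemic and is erased later.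

**Step 5**
Reactants: 9 3-ethoxy-4-(3-methylbut-2-en-1-yl)cyclobut-2-en-1-one; 10 (E)-β-bromostyrene
Product: 13 4-(3-methylbut-2-en-1-yl)-3-[(E)-2-phenylethenyl]cyclobut-2-en-1-one (racemic), via (E)-styryllithium 11 (not isolated), via tertiary cyclobutenol 12 (not isolated)
Conditions: 10 (1.3 equiv), t-BuLi (2.6 equiv), Et2O/THF, −78 °C; add 9, −78 °C; then 1 M aq HCl, 0 °C to rt
Reagents that add atoms: water O
Why: Stereoretentive bromine–lithium exchange gives 11, which adds 1,2 to the vinylogous ester carbonyl of 9; acid then ionises the tertiary allylic alcohol of 12 with push from the enol ether, and hydrolysis of the oxocarbenium ion completes a 1,3-carbonyl transposition that places styryl at C3 while leaving the E alkene and the racemic C4 centre untouched.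

**Step 6**
Reactants: 14 4-methylpent-3-enoic acid
Product: 15 ethyl 4-methylpent-3-enoate
Conditions: EtI, K2CO3, DMF, rt
Reagents that add atoms: iodoethane CCI
Why: SN2 O-alkylation of the carboxylate; avoiding acid prevents lactonisation of the β,γ-unsaturated acid onto its trisubstituted alkene.

**Step 7**
Reactants: 15 ethyl 4-methylpent-3-enoate
Product: 18 triisopropyl[(5-methylhex-4-en-1-yn-1-yl)oxy]silane, via dibromoketone enolate 16 (not isolated), via lithium ynolate 17 (not isolated)
Conditions: CH2Br2 (2.2 equiv), LiTMP (lithium 2,2,6,6-tetramethylpiperidide, 2.1 equiv), THF, −78 °C; add 15; then n-BuLi, −78 °C to rt; then i-Pr3SiOTf, −78 to 0 °C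
Reagents that add atoms: dibromomethane BrCBr (one alkyne carbon, delivered as LiCHBr2); triisopropylsilyl trifluoromethanesulfonate CC(C)[Si](C(C)C)(C(C)C)OS(=O)(=O)C(F)(F)F
Why: Kowalski ester homologation stopped at the ynolate: LiCHBr2 adds to the ester, the adduct collapses to enolate 16, bromine–lithium exchange and carbenoid 1,2-shift give ynolate 17, and the bulky silyl triflate reacts at oxygen rather than carbon to give the ynol silyl ether.

**Step 8**
Reactants: 13 4-(3-methylbut-2-en-1-yl)-3-[(E)-2-phenylethenyl]cyclobut-2-en-1-one; 18 triisopropyl[(5-methylhex-4-en-1-yn-1-yl)oxy]silane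
Product: 23 2,6-bis(3-methylbut-2-en-1-yl)-5-[(E)-2-phenylethenyl]-3-[(triisopropylsilyl)oxy]phenol, via vinylketene 19 (not isolated), via alkenylcyclobutenone 20 (not isolated), via dienylketene 21 (not isolated), via cyclohexadienone 22 (not isolated)
Conditions: 18 (1.3 equiv), toluene, 80 °C then 110 °C, dark, Ar
Reagents that add atoms: none
Why: Danheiser benzannulation: heating 13 causes reversible 4-electron conrotatory opening to vinylketene 19, whose ketene C=C undergoes [2+2] cycloaddition with the electron-rich siloxyalkyne to give 20, and a second 4-electron opening gives dienylketene 21. Ring A then closes by 6-electron disrotatory electrocyclisation of 21 between the ketene carbon (C1) and the prenyl-bearing CH terminus (C6), and cyclohexadienone 22 tautomerises to the phenol; overall the C1–C2 and C3–C4 bonds are new and C1–C6 is re-formed. The closest known reaction type is the thermal benzannulation of 3-substituted and 3,4-disubstituted cyclobutenones with trialkylsiloxyalkynes to give resorcinol monosilyl ethers. No stereocentre is created: the racemic C4 of 13 becomes aromatic C6, and the E alkene is not touched under thermal, light-free conditions. The step needs regioselective [2+2] cycloaddition, which the polarisation of 18 secures (its nucleophilic prenyl-bearing carbon bonds to the ketene carbonyl carbon, putting prenyl at C2 and the siloxy group at C3); the isolated prenyl alkenes are far poorer ketene partners, the cross-conjugated styryl branch cannot join an electrocyclisation, and outward rotation of the C4 prenyl leaves hydrogen inside for the 6-electron closure. The product should carry C1–OH free and C3–O silylated, which settles the differentiation of the two oxygens.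

**Step 9**
Reactants: 23 2,6-bis(3-methylbut-2-en-1-yl)-5-[(E)-2-phenylethenyl]-3-[(triisopropylsilyl)oxy]phenol
Product: 24 {3-methoxy-2,4-bis(3-methylbut-2-en-1-yl)-5-[(E)-2-phenylethenyl]phenoxy}triisopropylsilane
Conditions: NaH, MeI, DMF, 0 °C to rt
Reagents that add atoms: iodomethane CI
Why: Williamson O-methylation of the sodium phenoxide; the only free hydroxyl is the di-ortho-substituted C1 phenol, and anhydrous conditions should leave the C3 aryl silyl ether in place.

**Step 10**
Reactants: 24 {3-methoxy-2,4-bis(3-methylbut-2-en-1-yl)-5-[(E)-2-phenylethenyl]phenoxy}triisopropylsilane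
Product: 25 chiricanine C, 3-methoxy-2,4-bis(3-methylbut-2-en-1-yl)-5-[(E)-2-phenylethenyl]phenol
Conditions: Bu4NF, AcOH, THF, 0 °C
Reagents that add atoms: none
Why: Fluoride-induced desilylation driven by the strong Si–F bond; acetic acid buffering protonates the phenoxide as it forms, and nothing else in the molecule is fluoride-labile.

**Compound list**

1 | 2-methylbut-3-en-2-ol | CC(C)(O)C=C | starting material
2 | triethyl orthoacetate | CC(OCC)(OCC)OCC | starting material
3 | 1-ethoxy-1-[(2-methylbut-3-en-2-yl)oxy]ethene (mixed ketene acetal) | C=C(OCC)OC(C)(C)C=C | intermediate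
4 | ethyl 5-methylhex-4-enoate | CCOC(=O)CCC=C(C)C | intermediate
5 | 5-methylhex-4-enoic acid | OC(=O)CCC=C(C)C | intermediate
6 | 5-methylhex-4-enoyl chloride | ClC(=O)CCC=C(C)C | intermediate
7 | ethoxyacetylene | CCOC#C | starting material
8 | prenylketene (5-methylhexa-1,4-dien-1-one) | O=C=CCC=C(C)C | intermediate
9 | 3-ethoxy-4-(3-methylbut-2-en-1-yl)cyclobut-2-en-1-one (racemic) | O=C1C=C(OCC)C1CC=C(C)C | intermediate
10 | (E)-β-bromostyrene | Br/C=C/c1ccccc1 | starting material
11 | (E)-styryllithium | [Li]/C=C/c1ccccc1 | intermediate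
12 | 3-ethoxy-4-(3-methylbut-2-en-1-yl)-1-[(E)-2-phenylethenyl]cyclobut-2-en-1-ol (formed as its lithium alkoxide, diastereomer mixture) | CCOC1=CC(O)(/C=C/c2ccccc2)C1CC=C(C)C | intermediate
13 | 4-(3-methylbut-2-en-1-yl)-3-[(E)-2-phenylethenyl]cyclobut-2-en-1-one (racemic) | O=C1C=C(/C=C/c2ccccc2)C1CC=C(C)C | intermediate
14 | 4-methylpent-3-enoic acid | CC(C)=CCC(=O)O | starting material
15 | ethyl 4-methylpent-3-enoate | CCOC(=O)CC=C(C)C | intermediate
16 | lithium 1,1-dibromo-5-methylhexa-1,4-dien-2-olate | [Li]OC(CC=C(C)C)=C(Br)Br | intermediate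
17 | lithium 5-methylhex-4-en-1-yn-1-olate | [Li]OC#CCC=C(C)C | intermediate
18 | triisopropyl[(5-methylhex-4-en-1-yn-1-yl)oxy]silane | CC(C)=CCC#CO[Si](C(C)C)(C(C)C)C(C)C | intermediate
19 | 7-methyl-3-[(E)-2-phenylethenyl]octa-1,3,6-trien-1-one (vinylketene, prenyl CH2 trans to the ketene CH across C3=C4) | O=C=C/C(=C/CC=C(C)C)/C=C/c1ccccc1 | intermediate
20 | 2-(3-methylbut-2-en-1-yl)-4-{5-methyl-1-[(E)-2-phenylethenyl]hexa-1,4-dien-1-yl}-3-[(triisopropylsilyl)oxy]cyclobut-2-en-1-one (racemic) | O=C1C(CC=C(C)C)=C(O[Si](C(C)C)(C(C)C)C(C)C)C1/C(=C/CC=C(C)C)/C=C/c1ccccc1 | intermediate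
21 | 9-methyl-2-(3-methylbut-2-en-1-yl)-5-[(E)-2-phenylethenyl]-3-[(triisopropylsilyl)oxy]deca-1,3,5,8-tetraen-1-one (dienylketene, C2 and C5 cis across C3=C4) | O=C=C(CC=C(C)C)/C(O[Si](C(C)C)(C(C)C)C(C)C)=C\C(\C=C\c1ccccc1)=C\CC=C(C)C | intermediate
22 | 2,6-bis(3-methylbut-2-en-1-yl)-5-[(E)-2-phenylethenyl]-3-[(triisopropylsilyl)oxy]cyclohexa-2,4-dien-1-one (racemic) | O=C1C(CC=C(C)C)=C(O[Si](C(C)C)(C(C)C)C(C)C)C=C(/C=C/c2ccccc2)C1CC=C(C)C | intermediate
23 | 2,6-bis(3-methylbut-2-en-1-yl)-5-[(E)-2-phenylethenyl]-3-[(triisopropylsilyl)oxy]phenol | Oc1c(CC=C(C)C)c(O[Si](C(C)C)(C(C)C)C(C)C)cc(/C=C/c2ccccc2)c1CC=C(C)C | intermediate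
24 | {3-methoxy-2,4-bis(3-methylbut-2-en-1-yl)-5-[(E)-2-phenylethenyl]phenoxy}triisopropylsilane | COc1c(CC=C(C)C)c(O[Si](C(C)C)(C(C)C)C(C)C)cc(/C=C/c2ccccc2)c1CC=C(C)C | intermediate
25 | chiricanine C, 3-methoxy-2,4-bis(3-methylbut-2-en-1-yl)-5-[(E)-2-phenylethenyl]phenol | COc1c(CC=C(C)C)c(O)cc(/C=C/c2ccccc2)c1CC=C(C)C | target

**Totals**

Total step count: 10. Longest linear sequence: 8 steps (steps 1, 2, 3, 4, 5, 8, 9, 10).

**Steps most likely to fail**

Step 8. The C4 prenyl group may rotate inward during ring opening, after which a 1,5-hydrogen shift drains the vinylketene to a dienal. The 6-electron closure at the substituted terminus may also be slow enough for ketene dimerisation or O-acylation of the product phenol by the vinylketene to take over. The fallback sets out from 10 (through 11) and comes back at 23. Styryllithium 11 would be added to purchased 3-ethoxycyclobut-2-en-1-one to give the carbinol 3-ethoxy-1-[(E)-2-phenylethenyl]cyclobut-2-en-1-ol F1. Dilute HCl would convert it into 3-[(E)-2-phenylethenyl]cyclobut-2-en-1-one F2, a cyclobutenone with an unsubstituted C4. Heating F2 with 18 in toluene should give 2-(3-methylbut-2-en-1-yl)-5-[(E)-2-phenylethenyl]-3-[(triisopropylsilyl)oxy]phenol F3, in which C6 still carries hydrogen. The missing prenyl would then be put on C6, the only free ortho position, by ortho C-alkylation of the sodium phenoxide (NaH, prenyl bromide, toluene), giving 23.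

Step 7. LiCHBr2 or residual amide may abstract a proton from the doubly activated CH2 of 15 (allylic and alpha to the ester) faster than it adds to the carbonyl, and base may isomerise the skipped enyne after silylation. The fallback sets out from 4 and comes back at 18 (through 17). Ester 4, whose alkene is remote from the ester, would be brominated twice at C2 (LiN(SiMe3)2 then CBr4, THF, −78 °C, run twice). This gives first ethyl 2-bromo-5-methylhex-4-enoate F4 and then ethyl 2,2-dibromo-5-methylhex-4-enoate F5. Treating F5 with t-BuLi (4 equiv, THF, −78 to 0 °C) should cause double bromine–lithium exchange and loss of lithium ethoxide to give the same ynolate 17, which is silylated with i-Pr3SiOTf as before.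

Step 5. Elimination of HBr from 10 to phenylacetylide may compete with the exchange, the alkenyllithium may lose its E geometry, or the dienone may decompose during the acid transposition. The fallback sets out from 9 and comes back at 23, and it builds the E alkene last. CH2=CHMgBr would add to 9 (THF, −78 °C) to give 1-ethenyl-3-ethoxy-4-(3-methylbut-2-en-1-yl)cyclobut-2-en-1-ol F6. Dilute HCl would transpose it to 3-ethenyl-4-(3-methylbut-2-en-1-yl)cyclobut-2-en-1-one F7. Benzannulation of F7 with 18 in toluene should give 5-ethenyl-2,6-bis(3-methylbut-2-en-1-yl)-3-[(triisopropylsilyl)oxy]phenol F8. A Heck arylation of the terminal vinyl group with iodobenzene (Pd(OAc)2, P(o-tol)3, Et3N, DMF, 80 °C), which is inherently E-selective, would then give 23.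

**Further compounds**

F1 | step 8 | 3-ethoxy-1-[(E)-2-phenylethenyl]cyclobut-2-en-1-ol | CCOC1=CC(O)(/C=C/c2ccccc2)C1
F2 | step 8 | 3-[(E)-2-phenylethenyl]cyclobut-2-en-1-one | O=C1C=C(/C=C/c2ccccc2)C1
F3 | step 8 | 2-(3-methylbut-2-en-1-yl)-5-[(E)-2-phenylethenyl]-3-[(triisopropylsilyl)oxy]phenol | Oc1cc(/C=C/c2ccccc2)cc(O[Si](C(C)C)(C(C)C)C(C)C)c1CC=C(C)C
F4 | step 7 | ethyl 2-bromo-5-methylhex-4-enoate | CCOC(=O)C(Br)CC=C(C)C
F5 | step 7 | ethyl 2,2-dibromo-5-methylhex-4-enoate | CCOC(=O)C(Br)(Br)CC=C(C)C
F6 | step 5 | 1-ethenyl-3-ethoxy-4-(3-methylbut-2-en-1-yl)cyclobut-2-en-1-ol | CCOC1=CC(O)(C=C)C1CC=C(C)C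
F7 | step 5 | 3-ethenyl-4-(3-methylbut-2-en-1-yl)cyclobut-2-en-1-one | O=C1C=C(C=C)C1CC=C(C)C
F8 | step 5 | 5-ethenyl-2,6-bis(3-methylbut-2-en-1-yl)-3-[(triisopropylsilyl)oxy]phenol | Oc1c(CC=C(C)C)c(O[Si](C(C)C)(C(C)C)C(C)C)cc(C=C)c1CC=C(C)C
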